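common to all: electrophile 38 mM (fed, over 3.0 h); nucleophile 39.9 mM

| charge | free base | remark | time |
|---|---|---|---|
| oak | 27 mM | run made earlier |  |
| cedar | 42 mM | run made earlier |  |
| noon | 30.0 mM |  | 30 h |
| dusk | 51.0 mM |  | 30 h |
| midnight | 40.0 mM |  | 30 h |

- oak (time / h: electrophile / %, product / %): 2.00: 59, 6; 5.00: 64, 25; 10.0: 37, 44; 15.0: 25, 51
- cedar (time / h: electrophile / %, product / %): 1.33: 41, 1; 3.00: 80, 13; 6.00: 56, 28; 15.0: 24, 55

(readings scatter by 2 percentage points)

- percentages count the whole charge, also what has not yet gone in

* part of the electrophile that has reacted at the end, noon
* part of the electrophile that has reacted at the end, dusk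
* part of the electrophile that has reacted at the end, midnight
* what raising the concentration of free base from its lowest to its highest value here does to the part of the electrophile that has reacted (changes below 5 percentage points count as none) (it rises / it falls / no change)

1. The amounts are close: 38 mM of electrophile, the limiting reagent, meets 39.9 mM of nucleophile. So I let [electrophile] and [nucleophile] fall together, and after the feed the reciprocal of the remaining electrophile fraction should grow linearly in time.

2. Oak gives a slope of 0.259 h⁻¹ and cedar 0.265 h⁻¹. Their mean, 0.262 h⁻¹, is my reciprocal clock, the hourly gain in charge over remaining electrophile, an apparent second-order rate constant read from the readings.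

3. Which inputs matter? Cedar's reading at 15.0 h, off by 2 percentage points, shifts the electrophile left at 30 h by 0.51 points. The same slip carried into the mean clock shifts it by 0.42 points, which is less. Using oak's clock, at 27 mM of free base, instead of cedar's, at 42 mM, shifts it by 0.12 points, which is less.

4. Starting from oak, I reckon 87.4% reacted for noon. Starting from cedar, I reckon 87.6% for dusk, with midnight between them: no change.

5. The forecast stands higher than my reckoning, at 90%, 92% and 91%; its answer on the trend, no change, rests on the words “base has little kinetic effect”.

6. The flask gives 88.2%, 89.2% and 88.9%, so no change: the change is 0.97 points, below 5 points. The forecast held.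

    electrophile + nucleophile → acid set free + product (k = 0.0470 L mol⁻¹ min⁻¹)
    nucleophile + acid set free ⇌ protonated nucleophile, settled at all times (K = 9800 L mol⁻¹)
    acid set free + free base ⇌ salt of the base, settled at all times (K = 1.00 × 10⁵ L mol⁻¹)
    2 electrophile → homo dimer (k = 0.0150 L mol⁻¹ min⁻¹)
    free base ⇌ dormant form (K = 0.700, k = 7.80 × 10⁻⁴ min⁻¹)

7. In dusk, electrophile goes to product 2.1 times as fast as to homo dimer at 6.17 h and 5.3 times as fast at 30.0 h. Both steps are second order, and the clock's 12.4% left stands against 10.8% in dusk. For the same flask as dusk read at 20 h, the clock gives 18.3% left; the computed flask holds 18.2%, so 81.8% has reacted.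

The runs stem from a simulated flask with constants of no real substance; the scatter is artificial.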